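How slowly E and X turn into each other is what I have to read from these runs. I take E to give L and X to give another product, both over G. If they did not cross, the L at the end of a flask equals the share of E in the charge. If they crossed at once (the Curtin–Hammett limit), L ends at one fixed share, the mix, whatever the charge.

| flask | E | X | G | remark | time |
|---|---|---|---|---|---|
| west | 0.25 M | 0.34 equiv | 0.2 mol% | run made earlier |  |
| south | 0.25 M | 1.3 equiv | 0.2 mol% | run made earlier |  |
| east | 0.46 M | 0.25 equiv | 0.2 mol% | run made earlier |  |
| autumn | 1.0 M | 1.00 equiv | 0.2 mol% |  | 12 d |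
| midnight | 0.25 M | 0.250 equiv | 0.2 mol% |  | 12 d |
| dusk | 1.0 M | 0.250 equiv | 0.2 mol% |  | 12 d |
| spring | 0.25 M | 1.00 equiv | 0.2 mol% |  | 12 d |

| run | time / d | L / % |
|---|---|---|
| west | 0.625 | 40.1 |
| west | 1.67 | 53.0 |
| west | 3.00 | 60.0 |
| west | 5.00 | 65.1 |
| west | 8.00 | 68.3 |
| west | 10.0 | 67.3 |
| west | 12.0 | 68.4 |
| south | 1.67 | 37.4 |
| south | 3.00 | 43.0 |
| south | 5.00 | 48.0 |
| south | 6.00 | 48.7 |
| south | 8.00 | 50.5 |
| south | 10.0 | 51.8 |
| south | 12.0 | 52.3 |
| east | 1.04 | 57.6 |
| east | 3.00 | 67.8 |
| east | 6.00 | 72.4 |
| east | 8.00 | 74.1 |
| east | 12.0 | 74.0 |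

(each reading ± 0.5 percentage points)

- in a conversion X counts as not yet reacted

1. the flasks put in order of amount of L, in percent of the E and X together charged, best first, at 12 d (autumn / midnight / dusk / spring)
2. the same order at 2.5 d (autumn / midnight / dusk / spring)
3. the amount of L, in percent of the E and X together charged of the flask you put first, at 12 d
4. the amount of L, in percent of the E and X together charged of the flask you put last, at 12 d

At 0.25 M of E, the west run charges 74.6% as E and ends at 68.4%, while the south run charges 43.5% and ends at 52.3%. West falls below its share and south rises above it, so both stand between the extremes. The points of L gained per point of E share are 0.517, and this is the pass-through: one without crossing, zero with instant crossing. Taking L as straight in the share, that line meets its own share at a mix of 61.7%, a reading that carries the scatter of the two runs.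

I assume the mix holds in the east run, and its 74.0% then gives a pass-through of 0.671 at 0.46 M. Extending the fall of one minus the pass-through as a power of concentration, exponent 0.632, I reach 0.799 at 1.0 M, which is an extrapolation.

My order at 12 d is therefore dusk 76.3%, midnight 71.2%, spring 55.7%, autumn 52.4%.

Earlier on, the west run had 87.7% of its last reading at 3.00 d, the south run 82.2% at 3.00 d and the east run 91.6% at 3.00 d. I carry these fractions to 2.5 d, although they were read later, with west standing for midnight, south for spring, and east for dusk and autumn, although east has less E than those two. So I put dusk near 69.9%, midnight near 62.4%, autumn near 48.0% and spring near 45.8%, and spring and autumn swap.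

The forecast, reading that “each X caps a chain, E inserts reversibly”, gives dusk > autumn > midnight > spring at 12 d and dusk > autumn > midnight > spring at 2.5 d, with 85% first and 56% last. It parts from my reckoning by keeping autumn second.

    E ⇌ X (K = 0.220, k = 3.50 × 10⁻⁶ s⁻¹)
    E + G → G + L (k = 0.0540 M⁻¹ s⁻¹)
    G + X → G + D (k = 0.110 M⁻¹ s⁻¹)
    2 G ⇌ Q (K = 38000 M⁻¹, k = 0.0390 M⁻¹ s⁻¹)
    2 G → J (k = 0.00770 M⁻¹ s⁻¹)

The flasks give dusk > midnight > spring > autumn at 12 d, with dusk at 75.4% and autumn at 51.8%, and dusk > midnight > autumn > spring at 2.5 d. Dusk and autumn together show a pass-through of 0.787 against my 0.799. For the neighbour of dusk with 0.420 equiv of X, 0.799 gives 68.7%, and that flask holds 67.9%. In dusk, half of the turnover of E to L up to 12 d is done by 0.125 d. In dusk, E and X, both ways together and by that step alone, relax more slowly than that, with a relaxation half-life of 0.413 d.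

The earlier runs and the new flask come from a simulation from invented constants; scatter was added.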